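**Plan**

- Retrosynthesis: after the O–Si bond, a CO2H helper is placed on ring C-11 of the target (the CH2 next to the side-chain methine C-12). The unit C11(CO2H)–C12–C(=CH2)R, a ring CH/CH pair carrying an exocyclic 2-substituted vinyl group on the 14-membered ring, is the γ,δ-unsaturated-acid retron of an ester-enolate Claisen rearrangement, so the C11–C12 bond is cut to give an 18-membered (E)-allylic macrolactone.
- Further cuts: lactone C–O (seco hydroxy acid); the C=C of the trisubstituted allylic alcohol (Wittig); the allylic CH2–CH2 bond beside the (Z)-alkene (copper-catalysed Grignard/allylic acetate coupling); the CH2–CH2CO2R bond (acetate enolate alkylation).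
- Forward: neryl acetate gives ester 4 (3 steps); an oxazolidinone sequence gives the chiral bromide 12 (5 steps); union gives 14; the allyl group is taken to the aldehyde, the (E)-enoate and the allylic alcohol; the seco acid is closed to the 18-membered lactone (step 16), which is contracted to the 14-membered carbocycle (step 17); decarboxylation and desilylation follow.
- Stereochemistry: C-1 comes from auxiliary-controlled hydroxymethylation (step 5); C-12 from the reagent-controlled chair Claisen (step 17); the (4Z)-alkene from nerol; the (8E)-alkene from E-selective SeO2 oxidation; the exocyclic methylene is created by the rearrangement itself.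

Key step: step 17

Assumption: the sense of induction of the (S,S)-controller in step 17 (SMILES FC(F)(F)c1cc(cc(c1)C(F)(F)F)S(=O)(=O)N1[C@@H](c2ccccc2)[C@H](c2ccccc2)N(S(=O)(=O)c2cc(cc(c2)C(F)(F)F)C(F)(F)F)B1Br) is assigned by analogy with acyclic (E)-allyl esters as Re face of the enolate carbon to Re face of the alkene carbon. The mirror-image controller would give the opposite pairing. Either configuration at the carboxyl-bearing carbon leads to the same target, because that centre is erased in step 18.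

**Route**

Step 1
Reactants: 1 neryl acetate, (2Z)-3,7-dimethylocta-2,6-dien-1-yl acetate
Product: 2 (2Z,6E)-8-hydroxy-3,7-dimethylocta-2,6-dien-1-yl acetate
Conditions: SeO2 (cat.), t-BuOOH, salicylic acid (cat.), CH2Cl2, rt
Reagents that add atoms: selenium dioxide, O=[Se]=O (oxygen carrier); tert-butyl hydroperoxide, CC(C)(C)OO (terminal oxidant)
Why: SeO2 allylic oxidation (ene reaction, then [2,3]-sigmatropic shift of the allylseleninic acid) should attack the (E)-methyl of the terminal isopropylidene group, the 2,3-alkene being deactivated by the allylic acetate, and give the (E)-allylic alcohol.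

Step 2
Reactants: 2 (2Z,6E)-8-hydroxy-3,7-dimethylocta-2,6-dien-1-yl acetate
Product: 3 (2Z,6E)-8-bromo-3,7-dimethylocta-2,6-dien-1-yl acetate
Conditions: CBr4, PPh3, CH2Cl2, 0 °C
Reagents that add atoms: tetrabromomethane, BrC(Br)(Br)Br
Why: The Appel reaction converts the primary allylic alcohol into the bromide by SN2 displacement of the oxyphosphonium group under neutral conditions that leave the acetate and both alkene geometries untouched.

Step 3
Reactants: 3 (2Z,6E)-8-bromo-3,7-dimethylocta-2,6-dien-1-yl acetate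
Product: 4 tert-butyl (4E,8Z)-10-acetoxy-4,8-dimethyldeca-4,8-dienoate
Conditions: LiN(iPr)2, tert-butyl acetate, THF, −78 °C; then 3, DMPU, −78 °C
Reagents that add atoms: tert-butyl acetate, CC(=O)OC(C)(C)C
Why: The lithium enolate of tert-butyl acetate should be C-alkylated by the primary allylic bromide (SN2, no transposition because the γ-carbon is trisubstituted) at −78 °C, where attack on the acetate carbonyl is slow; the bulky ester is chosen to survive steps 9 and 14.

Step 4
Reactants: 5 (R)-4-benzyloxazolidin-2-one; 6 pent-4-enoyl chloride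
Product: 7 (R)-4-benzyl-3-(pent-4-enoyl)oxazolidin-2-one
Conditions: Et3N, DMAP (cat.), CH2Cl2, 0 °C to rt
Reagents that add atoms: none
Why: DMAP-catalysed N-acylation of the oxazolidinone by the acid chloride (nucleophilic acyl substitution).

Step 5
Reactants: 7 (R)-4-benzyl-3-(pent-4-enoyl)oxazolidin-2-one
Product: 9 (R)-4-benzyl-3-[(2S)-2-(hydroxymethyl)pent-4-enoyl]oxazolidin-2-one, via titanium enolate 8 (not isolated)
Conditions: TiCl4, iPr2NEt, CH2Cl2, 0 °C; then 1,3,5-trioxane, TiCl4, 0 °C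
Reagents that add atoms: 1,3,5-trioxane, C1OCOCO1
Why: The chelated (Z)-titanium enolate of the N-acyl oxazolidinone is hydroxymethylated by TiCl4-activated formaldehyde on the face opposite the benzyl group (auxiliary-controlled aldol-type reaction), which sets the future C-1 stereocentre.

Step 6
Reactants: 9 (R)-4-benzyl-3-[(2S)-2-(hydroxymethyl)pent-4-enoyl]oxazolidin-2-one
Product: 10 (R)-4-benzyl-3-[(2S)-2-{[(tert-butyldiphenylsilyl)oxy]methyl}pent-4-enoyl]oxazolidin-2-one
Conditions: TBDPSCl, imidazole, CH2Cl2, rt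
Reagents that add atoms: tert-butyl(chloro)diphenylsilane, CC(C)(C)[Si](Cl)(c1ccccc1)c1ccccc1
Why: Imidazole-promoted silylation of the primary alcohol gives a robust silyl ether that is meant to last to the final step.

Step 7
Reactants: 10 (R)-4-benzyl-3-[(2S)-2-{[(tert-butyldiphenylsilyl)oxy]methyl}pent-4-enoyl]oxazolidin-2-one
Product: 11 (2R)-2-{[(tert-butyldiphenylsilyl)oxy]methyl}pent-4-en-1-ol
Conditions: LiBH4, H2O (1 equiv), Et2O, 0 °C
Reagents that add atoms: none
Why: LiBH4 reductively cleaves the imide to the primary alcohol without touching the α-stereocentre or the silyl ether, and releases the auxiliary 5.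

Step 8
Reactants: 11 (2R)-2-{[(tert-butyldiphenylsilyl)oxy]methyl}pent-4-en-1-ol
Product: 12 {[(2S)-2-(bromomethyl)pent-4-en-1-yl]oxy}(tert-butyl)diphenylsilane
Conditions: CBr4, PPh3, CH2Cl2, 0 °C
Reagents that add atoms: tetrabromomethane, BrC(Br)(Br)Br
Why: The Appel reaction replaces the primary hydroxyl by bromide (SN2 at CH2), so the adjacent stereocentre is not involved.

Step 9
Reactants: 12 {[(2S)-2-(bromomethyl)pent-4-en-1-yl]oxy}(tert-butyl)diphenylsilane; 4 tert-butyl (4E,8Z)-10-acetoxy-4,8-dimethyldeca-4,8-dienoate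
Product: 14 tert-butyl (4E,8Z,12S)-12-{[(tert-butyldiphenylsilyl)oxy]methyl}-4,8-dimethylpentadeca-4,8,14-trienoate, via Grignard reagent 13 (not isolated)
Conditions: Mg, THF, rt; then 4, Li2CuCl4 (3 mol %), THF, −20 to 0 °C
Reagents that add atoms: none
Why: Copper-catalysed allylic substitution of the primary allylic acetate by the alkyl Grignard reagent (via an alkylcuprate) should occur at the unhindered α-carbon with retention of the (Z)-alkene, and faster than Grignard addition to the hindered tert-butyl ester.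

Step 10
Reactants: 14 tert-butyl (4E,8Z,12S)-12-{[(tert-butyldiphenylsilyl)oxy]methyl}-4,8-dimethylpentadeca-4,8,14-trienoate
Product: 16 tert-butyl (4E,8Z,12S)-12-{[(tert-butyldiphenylsilyl)oxy]methyl}-15-hydroxy-4,8-dimethylpentadeca-4,8-dienoate, via B-alkyl-9-BBN adduct 15 (not isolated)
Conditions: 9-BBN, THF, 0 °C to rt; then NaOH, H2O2, 0 °C
Reagents that add atoms: hydrogen peroxide, OO
Why: 9-BBN hydroborates only the monosubstituted alkene (anti-Markovnikov), the trisubstituted alkenes being far slower, and brief alkaline peroxide oxidation gives the primary alcohol with the tert-butyl ester intact.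

Step 11
Reactants: 16 tert-butyl (4E,8Z,12S)-12-{[(tert-butyldiphenylsilyl)oxy]methyl}-15-hydroxy-4,8-dimethylpentadeca-4,8-dienoate
Product: 17 tert-butyl (4E,8Z,12S)-12-{[(tert-butyldiphenylsilyl)oxy]methyl}-4,8-dimethyl-15-oxopentadeca-4,8-dienoate
Conditions: DMP (1,1,1-triacetoxy-1,1-dihydro-1,2-benziodoxol-3(1H)-one), CH2Cl2, rt
Reagents that add atoms: none
Why: Periodinane oxidation of the primary alcohol stops at the aldehyde and does not affect alkenes, the silyl ether or the ester.

Step 12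
Reactants: 18 ethyl (triphenyl-λ5-phosphanylidene)acetate; 19 5-bromo-2-methylpent-2-ene
Product: 21 ethyl 6-methyl-2-(triphenyl-λ5-phosphanylidene)hept-5-enoate, via phosphonium bromide 20 (not isolated)
Conditions: NaI (cat.), MeCN, reflux; then aq. NaOH, CH2Cl2
Reagents that add atoms: none
Why: C-Alkylation of the stabilised ylide by the primary bromide (iodide formed in the flask, Finkelstein exchange) gives the phosphonium salt, which aqueous NaOH deprotonates to the α-substituted stabilised ylide.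

Step 13
Reactants: 17 tert-butyl (4E,8Z,12S)-12-{[(tert-butyldiphenylsilyl)oxy]methyl}-4,8-dimethyl-15-oxopentadeca-4,8-dienoate; 21 ethyl 6-methyl-2-(triphenyl-λ5-phosphanylidene)hept-5-enoate
Product: 22 tert-butyl (4E,8Z,12S,15E)-12-{[(tert-butyldiphenylsilyl)oxy]methyl}-16-(ethoxycarbonyl)-4,8,20-trimethylhenicosa-4,8,15,19-tetraenoate
Conditions: toluene, 80 °C
Reagents that add atoms: none
Why: The Wittig reaction of an α-substituted ester-stabilised ylide with an unbranched aldehyde should give the (E)-trisubstituted enoate (ester trans to the chain), as is usual for stabilised ylides.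

Step 14
Reactants: 22 tert-butyl (4E,8Z,12S,15E)-12-{[(tert-butyldiphenylsilyl)oxy]methyl}-16-(ethoxycarbonyl)-4,8,20-trimethylhenicosa-4,8,15,19-tetraenoate
Product: 23 tert-butyl (4E,8Z,12S,15E)-12-{[(tert-butyldiphenylsilyl)oxy]methyl}-16-(hydroxymethyl)-4,8,20-trimethylhenicosa-4,8,15,19-tetraenoate
Conditions: iBu2AlH (2.2 equiv), CH2Cl2, −78 °C; aq. sodium potassium tartrate
Reagents that add atoms: none
Why: iBu2AlH reduces the conjugated ethyl ester to the allylic alcohol (1,2-reduction) at −78 °C, where the hindered tert-butyl ester should react much more slowly (chemoselective ester reduction).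

Step 15
Reactants: 23 tert-butyl (4E,8Z,12S,15E)-12-{[(tert-butyldiphenylsilyl)oxy]methyl}-16-(hydroxymethyl)-4,8,20-trimethylhenicosa-4,8,15,19-tetraenoate
Product: 25 (4E,8Z,12S,15E)-12-{[(tert-butyldiphenylsilyl)oxy]methyl}-16-(hydroxymethyl)-4,8,20-trimethylhenicosa-4,8,15,19-tetraenoic acid, via bis-trimethylsilyl derivative 24 (not isolated)
Conditions: Me3SiOTf, 2,6-lutidine, CH2Cl2, 0 °C; then 5% aq. citric acid, THF, rt
Reagents that add atoms: none
Why: Me3SiOTf silylates the ester carbonyl and expels the tert-butyl cation as isobutene (lutidine as proton trap); the resulting trimethylsilyl ester and the trimethylsilyl ether of the allylic alcohol are hydrolysed by dilute acid while the TBDPS ether and the alkenes should survive (non-hydrolytic tert-butyl ester cleavage).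

Step 16
Reactants: 25 (4E,8Z,12S,15E)-12-{[(tert-butyldiphenylsilyl)oxy]methyl}-16-(hydroxymethyl)-4,8,20-trimethylhenicosa-4,8,15,19-tetraenoic acid
Product: 27 (5E,9Z,13S,16E)-13-{[(tert-butyldiphenylsilyl)oxy]methyl}-5,9-dimethyl-17-(4-methylpent-3-en-1-yl)-1-oxacyclooctadeca-5,9,16-trien-2-one, via mixed anhydride 26 (not isolated)
Conditions: 2,4,6-Cl3C6H2COCl, Et3N, THF, rt; then slow addition to DMAP, toluene, 60 °C, high dilution
Reagents that add atoms: none
Why: Yamaguchi macrolactonisation: DMAP attacks the mixed aroyl anhydride and the acylpyridinium is captured by the remote primary allylic hydroxyl under high dilution, closing the 18-membered lactone without touching the allylic C–O bond or any alkene geometry.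

Step 17
Reactants: 27 (5E,9Z,13S,16E)-13-{[(tert-butyldiphenylsilyl)oxy]methyl}-5,9-dimethyl-17-(4-methylpent-3-en-1-yl)-1-oxacyclooctadeca-5,9,16-trien-2-one
Product: 30 (1S,3E,7Z,11S,14S)-11-{[(tert-butyldiphenylsilyl)oxy]methyl}-3,7-dimethyl-14-(6-methylhepta-1,5-dien-2-yl)cyclotetradeca-3,7-diene-1-carboxylic acid, via boron ketene acetal 28 (not isolated), via boron carboxylate 29 (not isolated)
Conditions: (S,S)-2-bromo-4,5-diphenyl-1,3-bis{[3,5-bis(trifluoromethyl)phenyl]sulfonyl}-1,3,2-diazaborolidine (2 equiv), iPr2NEt, CH2Cl2, −78 °C, then −20 to 4 °C; H2O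
Reagents that add atoms: none
Why: Soft enolisation of the lactone by the chiral bromoborane and iPr2NEt gives the O-boron ketene acetal 28 (C-4 cis to O–B), whose allyl vinyl ether array C3=C2–O1–C18–C17=C16 undergoes a [3,3]-sigmatropic (Ireland–Claisen) shift to the boron carboxylate 29, which is hydrolysed on work-up. The closest known reaction type is the chiral-boron ester-enolate Claisen rearrangement of (E)-allylic esters, including its use for ring contraction of macrolactones to carbocycles. The 14-membered carbocycle is closed by ring contraction of the 18-membered lactone (C2, O1, C18 and C17 become exocyclic), the new C3–C16 bond forming suprafacially on both components within a six-membered chair transition state that the twelve-atom tether can span with both chain ends pseudo-equatorial. The configuration at the side-chain-bearing carbon (C-14 of 30, C-12 of the target) is controlled by the C2-symmetric bis-sulfonamide ligand on boron, which shields one enolate face, and is relayed through the chair and the (E)-geometry of the trisubstituted allylic alkene (Re face of C-3 to Re face of C-16); the carboxyl-bearing centre follows from the enolate geometry and is erased in step 18. The step needs facial selectivity under reagent control and a single enolisation site: the C-13 stereocentre lies three to four bonds from the reacting termini and should not override the reagent, the lactone has only one α-CH2, and the geometrically defined (E)-alkene from step 13 excludes the diastereomeric chair.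

Step 18
Reactants: 30 (1S,3E,7Z,11S,14S)-11-{[(tert-butyldiphenylsilyl)oxy]methyl}-3,7-dimethyl-14-(6-methylhepta-1,5-dien-2-yl)cyclotetradeca-3,7-diene-1-carboxylic acid
Product: 32 tert-butyl{[(1S,4Z,8E,12S)-5,9-dimethyl-12-(6-methylhepta-1,5-dien-2-yl)cyclotetradeca-4,8-dien-1-yl]methoxy}diphenylsilane, via thiohydroxamate ester 31 (not isolated)
Conditions: N-hydroxypyridine-2-thione, DCC, DMAP (cat.), CH2Cl2, rt, dark; then t-BuSH (excess), hν (tungsten lamp), 0 °C
Reagents that add atoms: none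
Why: Barton reductive decarboxylation: the O-acyl thiohydroxamate fragments under light to CO2 and the secondary ring radical, and hydrogen transfer from concentrated tert-butyl thiol should outrun 6-exo cyclisation or 1,2-vinyl shift, giving the ring CH2 and removing the helper carboxyl with its stereocentre.

Step 19
Reactants: 32 tert-butyl{[(1S,4Z,8E,12S)-5,9-dimethyl-12-(6-methylhepta-1,5-dien-2-yl)cyclotetradeca-4,8-dien-1-yl]methoxy}diphenylsilane
Product: 33 [(1S,4Z,8E,12S)-5,9-dimethyl-12-(6-methylhepta-1,5-dien-2-yl)cyclotetradeca-4,8-dien-1-yl]methanol (target)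
Conditions: Bu4NF, THF, rt
Reagents that add atoms: none
Why: Fluoride cleaves the Si–O bond (desilylation) and releases the primary alcohol; nothing else in the molecule is sensitive to fluoride or mild base.

**Compound list**

1 | neryl acetate, (2Z)-3,7-dimethylocta-2,6-dien-1-yl acetate | CC(C)=CCC/C(C)=C\COC(C)=O | starting material
2 | (2Z,6E)-8-hydroxy-3,7-dimethylocta-2,6-dien-1-yl acetate | OC/C(C)=C/CC/C(C)=C\COC(C)=O | intermediate
3 | (2Z,6E)-8-bromo-3,7-dimethylocta-2,6-dien-1-yl acetate | BrC/C(C)=C/CC/C(C)=C\COC(C)=O | intermediate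
4 | tert-butyl (4E,8Z)-10-acetoxy-4,8-dimethyldeca-4,8-dienoate | CC(C)(C)OC(=O)CC/C(C)=C/CC/C(C)=C\COC(C)=O | intermediate
5 | (R)-4-benzyloxazolidin-2-one | O=C1N[C@H](Cc2ccccc2)CO1 | starting material
6 | pent-4-enoyl chloride | C=CCCC(Cl)=O | starting material
7 | (R)-4-benzyl-3-(pent-4-enoyl)oxazolidin-2-one | C=CCCC(=O)N1[C@H](Cc2ccccc2)COC1=O | intermediate
8 | (Z)-trichlorotitanium enolate of 7 | C=CC/C=C(\O[Ti](Cl)(Cl)Cl)N1[C@H](Cc2ccccc2)COC1=O | intermediate (not isolated)
9 | (R)-4-benzyl-3-[(2S)-2-(hydroxymethyl)pent-4-enoyl]oxazolidin-2-one | O=C(N1[C@H](Cc2ccccc2)COC1=O)[C@@H](CC=C)CO | intermediate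
10 | (R)-4-benzyl-3-[(2S)-2-{[(tert-butyldiphenylsilyl)oxy]methyl}pent-4-enoyl]oxazolidin-2-one | O=C(N1[C@H](Cc2ccccc2)COC1=O)[C@@H](CC=C)CO[Si](c1ccccc1)(c1ccccc1)C(C)(C)C | intermediate
11 | (2R)-2-{[(tert-butyldiphenylsilyl)oxy]methyl}pent-4-en-1-ol | OC[C@@H](CC=C)CO[Si](c1ccccc1)(c1ccccc1)C(C)(C)C | intermediate
12 | {[(2S)-2-(bromomethyl)pent-4-en-1-yl]oxy}(tert-butyl)diphenylsilane | BrC[C@@H](CC=C)CO[Si](c1ccccc1)(c1ccccc1)C(C)(C)C | intermediate
13 | [(2S)-2-{[(tert-butyldiphenylsilyl)oxy]methyl}pent-4-en-1-yl]magnesium bromide | Br[Mg]C[C@@H](CC=C)CO[Si](c1ccccc1)(c1ccccc1)C(C)(C)C | intermediate (not isolated)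
14 | tert-butyl (4E,8Z,12S)-12-{[(tert-butyldiphenylsilyl)oxy]methyl}-4,8-dimethylpentadeca-4,8,14-trienoate | CC(C)(C)OC(=O)CC/C(C)=C/CC/C(C)=C\CC[C@H](CO[Si](c1ccccc1)(c1ccccc1)C(C)(C)C)CC=C | intermediate
15 | B-alkyl-9-borabicyclo[3.3.1]nonane adduct of 14 (boron on C-15) | CC(C)(C)OC(=O)CC/C(C)=C/CC/C(C)=C\CC[C@H](CO[Si](c1ccccc1)(c1ccccc1)C(C)(C)C)CCCB1C2CCCC1CCC2 | intermediate (not isolated)
16 | tert-butyl (4E,8Z,12S)-12-{[(tert-butyldiphenylsilyl)oxy]methyl}-15-hydroxy-4,8-dimethylpentadeca-4,8-dienoate | CC(C)(C)OC(=O)CC/C(C)=C/CC/C(C)=C\CC[C@H](CO[Si](c1ccccc1)(c1ccccc1)C(C)(C)C)CCCO | intermediate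
17 | tert-butyl (4E,8Z,12S)-12-{[(tert-butyldiphenylsilyl)oxy]methyl}-4,8-dimethyl-15-oxopentadeca-4,8-dienoate | CC(C)(C)OC(=O)CC/C(C)=C/CC/C(C)=C\CC[C@H](CO[Si](c1ccccc1)(c1ccccc1)C(C)(C)C)CCC=O | intermediate
18 | ethyl (triphenyl-λ5-phosphanylidene)acetate | CCOC(=O)C=P(c1ccccc1)(c1ccccc1)c1ccccc1 | starting material
19 | 5-bromo-2-methylpent-2-ene | CC(C)=CCCBr | starting material
20 | (1-ethoxy-6-methyl-1-oxohept-5-en-2-yl)triphenylphosphonium bromide | CCOC(=O)C(CCC=C(C)C)[P+](c1ccccc1)(c1ccccc1)c1ccccc1.[Br-] | intermediate (not isolated)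
21 | ethyl 6-methyl-2-(triphenyl-λ5-phosphanylidene)hept-5-enoate | CCOC(=O)C(CCC=C(C)C)=P(c1ccccc1)(c1ccccc1)c1ccccc1 | intermediate
22 | tert-butyl (4E,8Z,12S,15E)-12-{[(tert-butyldiphenylsilyl)oxy]methyl}-16-(ethoxycarbonyl)-4,8,20-trimethylhenicosa-4,8,15,19-tetraenoate | CC(C)(C)OC(=O)CC/C(C)=C/CC/C(C)=C\CC[C@H](CO[Si](c1ccccc1)(c1ccccc1)C(C)(C)C)CC/C=C(/C(=O)OCC)CCC=C(C)C | intermediate
23 | tert-butyl (4E,8Z,12S,15E)-12-{[(tert-butyldiphenylsilyl)oxy]methyl}-16-(hydroxymethyl)-4,8,20-trimethylhenicosa-4,8,15,19-tetraenoate | CC(C)(C)OC(=O)CC/C(C)=C/CC/C(C)=C\CC[C@H](CO[Si](c1ccccc1)(c1ccccc1)C(C)(C)C)CC/C=C(/CO)CCC=C(C)C | intermediate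
24 | trimethylsilyl ester and trimethylsilyl ether of 25 | C[Si](C)(C)OC(=O)CC/C(C)=C/CC/C(C)=C\CC[C@H](CO[Si](c1ccccc1)(c1ccccc1)C(C)(C)C)CC/C=C(/CO[Si](C)(C)C)CCC=C(C)C | intermediate (not isolated)
25 | (4E,8Z,12S,15E)-12-{[(tert-butyldiphenylsilyl)oxy]methyl}-16-(hydroxymethyl)-4,8,20-trimethylhenicosa-4,8,15,19-tetraenoic acid | OC(=O)CC/C(C)=C/CC/C(C)=C\CC[C@H](CO[Si](c1ccccc1)(c1ccccc1)C(C)(C)C)CC/C=C(/CO)CCC=C(C)C | intermediate
26 | mixed anhydride of 25 with 2,4,6-trichlorobenzoic acid | O=C(OC(=O)CC/C(C)=C/CC/C(C)=C\CC[C@H](CO[Si](c1ccccc1)(c1ccccc1)C(C)(C)C)CC/C=C(/CO)CCC=C(C)C)c1c(Cl)cc(Cl)cc1Cl | intermediate (not isolated)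
27 | (5E,9Z,13S,16E)-13-{[(tert-butyldiphenylsilyl)oxy]methyl}-5,9-dimethyl-17-(4-methylpent-3-en-1-yl)-1-oxacyclooctadeca-5,9,16-trien-2-one | O=C1CC/C(C)=C/CC/C(C)=C\CC[C@H](CO[Si](c2ccccc2)(c2ccccc2)C(C)(C)C)CC/C=C(/CO1)CCC=C(C)C | intermediate
28 | O-boron ketene acetal of 27 bearing the (S,S)-diazaborolidine (C-4 cis to O–B) | FC(F)(F)c1cc(cc(c1)C(F)(F)F)S(=O)(=O)N1[C@@H](c2ccccc2)[C@H](c2ccccc2)N(S(=O)(=O)c2cc(cc(c2)C(F)(F)F)C(F)(F)F)B1O/C1=C\C/C(C)=C/CC/C(C)=C\CC[C@H](CO[Si](c2ccccc2)(c2ccccc2)C(C)(C)C)CC/C=C(/CO1)CCC=C(C)C | intermediate (not isolated)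
29 | boron carboxylate (acyloxy diazaborolidine) of 30 | C=C(CCC=C(C)C)[C@@H]1[C@@H](C(=O)OB2N(S(=O)(=O)c3cc(cc(c3)C(F)(F)F)C(F)(F)F)[C@@H](c3ccccc3)[C@H](c3ccccc3)N2S(=O)(=O)c2cc(cc(c2)C(F)(F)F)C(F)(F)F)C/C(C)=C/CC/C(C)=C\CC[C@H](CO[Si](c2ccccc2)(c2ccccc2)C(C)(C)C)CC1 | intermediate (not isolated)
30 | (1S,3E,7Z,11S,14S)-11-{[(tert-butyldiphenylsilyl)oxy]methyl}-3,7-dimethyl-14-(6-methylhepta-1,5-dien-2-yl)cyclotetradeca-3,7-diene-1-carboxylic acid | C=C(CCC=C(C)C)[C@@H]1[C@@H](C(=O)O)C/C(C)=C/CC/C(C)=C\CC[C@H](CO[Si](c2ccccc2)(c2ccccc2)C(C)(C)C)CC1 | intermediate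
31 | 2-thioxopyridin-1(2H)-yl ester of 30 | C=C(CCC=C(C)C)[C@@H]1[C@@H](C(=O)On2ccccc2=S)C/C(C)=C/CC/C(C)=C\CC[C@H](CO[Si](c2ccccc2)(c2ccccc2)C(C)(C)C)CC1 | intermediate (not isolated)
32 | tert-butyl{[(1S,4Z,8E,12S)-5,9-dimethyl-12-(6-methylhepta-1,5-dien-2-yl)cyclotetradeca-4,8-dien-1-yl]methoxy}diphenylsilane | C=C(CCC=C(C)C)[C@@H]1CC/C(C)=C/CC/C(C)=C\CC[C@H](CO[Si](c2ccccc2)(c2ccccc2)C(C)(C)C)CC1 | intermediate
33 | [(1S,4Z,8E,12S)-5,9-dimethyl-12-(6-methylhepta-1,5-dien-2-yl)cyclotetradeca-4,8-dien-1-yl]methanol | C=C(CCC=C(C)C)[C@@H]1CC/C(C)=C/CC/C(C)=C\CC[C@H](CO)CC1 | target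

**Count and risks**

Total step count: 19. Longest linear sequence: 15 steps (steps 4–11 and 13–19, from 5 and 6).

Steps most likely to fail:

1. Step 17. The bulky bromoborane may enolise the macrolactone incompletely, the boron ketene acetal may rearrange too slowly, or the reagent may fail to dominate the facial choice at the alkene terminus, giving a mixture at the side-chain-bearing carbon. The fallback gives up reagent control and sets out from lactone 27. LiN(SiMe3)2 and t-BuMe2SiCl in THF/HMPA at −78 °C should give the silyl ketene acetal F1, which rearranges on warming in toluene through the same chair to the silyl ester F2 and its diastereomer, the silyl ester F3. Mild hydrolysis (K2CO3, MeOH/H2O) then gives acid 30 together with the (1R,14R)-acid F4. These are diastereomers because C-11 is fixed, so they can be separated by chromatography, and 30 returns to the route at step 18.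

2. Step 9. The alkylcopper intermediate may attack the γ-carbon (SN2′), the (Z)-alkene may be eroded through allylcopper equilibration, or the Grignard reagent may add to the ester or acetate carbonyl groups. The fallback inverts the order of events and sets out from bromide 12 (as Grignard reagent 13). This is coupled with neryl bromide F5 (from nerol and PBr3) under Li2CuCl4 catalysis at −78 °C, where no carbonyl group is present, to give the triene F6. SeO2/t-BuOOH oxidation of the terminal (E)-methyl gives the allylic alcohol F7, the Appel reaction gives the allylic bromide F8, and alkylation of the lithium enolate of tert-butyl acetate with F8 returns to the route at 14.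

3. Step 18. The secondary ring radical may cyclise onto the side-chain alkene, undergo a 1,2-vinyl shift, or the thiyl radical may isomerise the (Z)-alkene before hydrogen transfer. The fallback removes the helper carbon without free radicals and sets out from acid 30. Reduction with LiAlH4 gives the primary alcohol F9 and periodinane oxidation gives the aldehyde F10. Stoichiometric RhCl(PPh3)3 in refluxing toluene (Tsuji–Wilkinson decarbonylation) then extrudes CO to give 32, where the route is rejoined.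

**Further compounds**

F1 | step 17 | tert-butyldimethylsilyl ketene acetal of 27 (C-4 cis to O–Si) | CC(C)(C)[Si](C)(C)O/C1=C\C/C(C)=C/CC/C(C)=C\CC[C@H](CO[Si](c2ccccc2)(c2ccccc2)C(C)(C)C)CC/C=C(/CO1)CCC=C(C)C
F2 | step 17 | tert-butyldimethylsilyl ester of 30 | C=C(CCC=C(C)C)[C@@H]1[C@@H](C(=O)O[Si](C)(C)C(C)(C)C)C/C(C)=C/CC/C(C)=C\CC[C@H](CO[Si](c2ccccc2)(c2ccccc2)C(C)(C)C)CC1
F3 | step 17 | tert-butyldimethylsilyl ester of the (1R,14R)-diastereomer of 30 | C=C(CCC=C(C)C)[C@H]1[C@H](C(=O)O[Si](C)(C)C(C)(C)C)C/C(C)=C/CC/C(C)=C\CC[C@H](CO[Si](c2ccccc2)(c2ccccc2)C(C)(C)C)CC1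
F4 | step 17 | (1R,3E,7Z,11S,14R)-11-{[(tert-butyldiphenylsilyl)oxy]methyl}-3,7-dimethyl-14-(6-methylhepta-1,5-dien-2-yl)cyclotetradeca-3,7-diene-1-carboxylic acid | C=C(CCC=C(C)C)[C@H]1[C@H](C(=O)O)C/C(C)=C/CC/C(C)=C\CC[C@H](CO[Si](c2ccccc2)(c2ccccc2)C(C)(C)C)CC1
F5 | step 9 | neryl bromide, (2Z)-1-bromo-3,7-dimethylocta-2,6-diene | CC(C)=CCC/C(C)=C\CBr
F6 | step 9 | tert-butyl{[(2S,5Z)-6,10-dimethyl-2-(prop-2-en-1-yl)undeca-5,9-dien-1-yl]oxy}diphenylsilane | CC(C)=CCC/C(C)=C\CC[C@H](CO[Si](c1ccccc1)(c1ccccc1)C(C)(C)C)CC=C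
F7 | step 9 | (2E,6Z,10S)-10-{[(tert-butyldiphenylsilyl)oxy]methyl}-2,6-dimethyltrideca-2,6,12-trien-1-ol | OC/C(C)=C/CC/C(C)=C\CC[C@H](CO[Si](c1ccccc1)(c1ccccc1)C(C)(C)C)CC=C
F8 | step 9 | {[(2S,5Z,9E)-11-bromo-6,10-dimethyl-2-(prop-2-en-1-yl)undeca-5,9-dien-1-yl]oxy}(tert-butyl)diphenylsilane | BrC/C(C)=C/CC/C(C)=C\CC[C@H](CO[Si](c1ccccc1)(c1ccccc1)C(C)(C)C)CC=C
F9 | step 18 | [(1S,3E,7Z,11S,14S)-11-{[(tert-butyldiphenylsilyl)oxy]methyl}-3,7-dimethyl-14-(6-methylhepta-1,5-dien-2-yl)cyclotetradeca-3,7-dien-1-yl]methanol | C=C(CCC=C(C)C)[C@@H]1[C@@H](CO)C/C(C)=C/CC/C(C)=C\CC[C@H](CO[Si](c2ccccc2)(c2ccccc2)C(C)(C)C)CC1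
F10 | step 18 | (1S,3E,7Z,11S,14S)-11-{[(tert-butyldiphenylsilyl)oxy]methyl}-3,7-dimethyl-14-(6-methylhepta-1,5-dien-2-yl)cyclotetradeca-3,7-diene-1-carbaldehyde | C=C(CCC=C(C)C)[C@@H]1[C@@H](C=O)C/C(C)=C/CC/C(C)=C\CC[C@H](CO[Si](c2ccccc2)(c2ccccc2)C(C)(C)C)CC1
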